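## The problem

The target is a biflavone. Flavone 1 (rings A, C, B) is 5-hydroxy-7-methoxy-substituted with a 4'-methoxy ring B. Flavone 2 (rings D, E, F) is 5,7,4'-trihydroxylated and is bonded through its C8 to C2' of ring B. Ring B therefore carries two large sp2 groups on neighbouring carbons: C2 of flavone 1 at C1' and ring D at C2', with the methoxy group para to C1' and meta to C2'. The C2'–C8 biaryl bond has three ortho substituents, and its ring-D end sits between two oxygens. There is no stereocentre, so the difficulty is regiochemical throughout. First, the 1,2,4-pattern of ring B must be set. Second, the three phloroglucinol oxygens of ring D must be told apart: one of the two that flank C8 becomes the pyranone oxygen O1 of flavone 2, while the other (O7) and the para oxygen (O5) end as phenols. An error here gives the 6-linked isomer. Four phenols must be freed at the end beside two aryl methyl ethers, the pyranones open in hot alkali, and their C2–C3 double bonds can be over-reduced. The enabling feature is the adjacency of C1' and C2': a ring-B aryne across these carbons can take ring D as a nucleophile at C2' and a one-carbon electrophile, the future C2 of flavone 1, at C1'. The resulting carboxyl group then lies ortho to the biaryl bond and can lactonise onto one flanking oxygen of ring D, which marks that oxygen as the future O1.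

## Retrosynthesis

**Target 24 back to 23.** Three O–benzyl bonds are cut. Benzyl is chosen for ring D and ring F because hydrogenolysis leaves the two methyl ethers untouched, which no acid- or nucleophile-based dealkylation would guarantee. The chelated 5-hydroxyl of flavone 1 needs no protection. The forward step must spare both C2–C3 double bonds.

**Ring E: 23 back to 22, then to 20 and 21, then to 19.** The O1–C2 bond of flavone 2 is cut (oxidative cyclisation of 2'-hydroxychalcone 22), then the C2–C3 bond (Claisen–Schmidt condensation of methyl ketone 20 with 4-(benzyloxy)benzaldehyde 21), then the ring-D–acetyl bond (20 from 19). A Baker–Venkataraman sequence would require O-aroylation of a phenol wedged between ring B and the acetyl group; the chalcone route uses that phenol only in an intramolecular closure. Compound 19 has one free hydroxyl on ring D, and that hydroxyl decides both where the acetyl group enters and which oxygen closes ring E. The forward steps must acetylate ortho to that hydroxyl without losing benzyl ethers and must condense in base without opening ring C.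

**Ring C: 19 back to diketone 18, then to lactone 16 and acetophenone 17.** The O1–C2 and C2–C3 bonds of flavone 1 are cut. The acyl donor is the dibenzopyranone 16 and not an acid chloride, because the leaving group of the Claisen condensation is then the ring-D phenoxide itself. One reaction forms C2–C3 and unmasks exactly the oxygen that is to become O1 of flavone 2, while O5 and O7 stay benzylated. Ketone 17 is used unprotected as its polyanion, which gives the 5-hydroxyl of flavone 1 directly. The forward reaction asks for C-acylation by an aryl ester and for closure of the diketone by the ring-A hydroxyl and not by the ring-D one.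

**Lactone 16 back to 15, 14 and acid 13.** These are functional-group changes: two benzyl ethers (16 from 15), C6'–H in place of C6'–Cl (15 from 14), and the lactone C–O bond together with three acetals (14 from 13). In 13 ring D is still symmetric, so either flanking oxygen gives the same lactone; lactonisation is the point where the symmetry is broken usefully. Chlorine is removed at 14, before any benzyl ether exists, so the hydrogenolysis there is unambiguous.

**Key disconnection: 13 back to sulfonate 4, Grignard reagent 9 and carbon dioxide 7.** The C2'–C8 and C1'–C2 bonds are cut together across a C1'–C2' aryne. A cross-coupling at this position would have to join a 2,6-dioxygenated aryl metal to a ring B that already bears the ortho carbonyl. The aryne addition instead forms the crowded bond by attack on a strained triple bond and delivers the carbanion at C1' for carboxylation. The chlorine at C6' fixes the direction of addition; without it the 4'-methoxy group would give a weak bias the wrong way. The precursors are a benzene-level iodoaryl sulfonate and a metalated phloroglucinol ether.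

**Precursors.** Sulfonate 4 comes from 2-chloro-4-methoxyphenol 1 by ortho-iodination (2) and sulfonylation with 4-chlorobenzenesulfonyl chloride 3. Grignard reagent 9 comes from phloroglucinol 5 through tris(methoxymethyl) ether 6, lithiation between two acetal oxygens (8) and exchange of lithium for magnesium. The acetals direct the lithiation and later fall off in the acid that closes the lactone.

## Roads not taken

**Alternative 1:** Phenol-directed C–H carbonylation. The cut is the C1'–carbonyl bond; the biaryl bond is made earlier by cross-coupling an 8-haloflavone with a 3-methoxyphenylboron reagent to give the 7-hydroxy-8-(3-methoxyphenyl)flavone A1. In the key step A1 reacts with CO under Pd(OAc)2 with Cu(OAc)2 as oxidant: palladation of ring B directed by O7, CO insertion and C–O bond formation close the six-membered lactone A2.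
- Merits: flavone 2 is complete before the hard step. The coupling partner has no ortho substituent, so the biaryl bond is probably easier to make than by the aryne addition, and ring D needs no lactone to assign its oxygens. Palladation should prefer the ring-B position para to the methoxy group, which is the correct one.
- Weak points: A1 needs O7 free and O5 benzylated, the reverse of the natural reactivity order, which costs protecting-group steps. Halogenation at C8 must be selective over C6. The directing group is a 7-hydroxychromone, a weakly coordinating vinylogous acid, whereas the reaction type is established for simple 2-arylphenols. The lactone A2 must then be opened by the ring-A enolate with a complete flavone in the molecule.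
- Comparison: Alternative 1 is better on the biaryl bond. The chosen plan forms both ortho bonds of ring B at step 4 from simple materials, takes the one-carbon unit from carbon dioxide at low temperature, and places its risk early.

**Alternative 2:** Danheiser benzannulation. Three bonds of ring D are cut (C8–C8a, C6–C7, C4a–C8a). Heating 3-ethoxycyclobut-2-en-1-one A3 with the ring-B siloxyalkyne A4 gives, through a vinylketene, [2+2] addition, ring opening and six-electron electrocyclisation, the phenol A5.
- Merits: no biaryl coupling is needed, because the aryl–alkyne bond becomes the biaryl bond. The three oxygens of ring D emerge already distinct (hydroxyl, silyl ether, ethyl ether), which is a cleaner differentiation than the lactone device. The regiochemistry follows from the mechanism.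
- Weak points: A4 has to be made from a ring-B ester by ynolate chemistry and is sensitive. In A5 the C1' position is only a bromide, so the C1'–C2 bond still costs a metalation and carboxylation beside a free phenol. The ethyl ether at the future O5 can be removed beside two methyl ethers only by chelation-assisted cleavage once the C4 carbonyl is in place.
- Comparison: Alternative 2 is better on ring-D differentiation. The chosen plan reaches the same biaryl from two commodity phenols and installs the C1' carbon in the same operation.

**Alternative 3:** Two-directional cyclisation of a bichalcone. The cuts are O1–C2 of both flavones. The bis(2'-hydroxychalcone) A6 is heated with catalytic I2 in DMSO to close rings C and E together and give the tri-O-benzyl ether A7, which is the same structure as compound 23.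
- Merits: as an end game it is shorter than the chosen one, which closes rings C and E in separate operations (steps 8 and 11), and the cyclisation is very dependable.
- Weak points: the idea is silent on the C2'–C8 bond. A6 needs ring B as an aldehyde and ring D as a methyl ketone in one biaryl, so two different crossed condensations must be ordered with protection to avoid scrambling. The single free hydroxyl on ring D of A6 presupposes the same differentiation problem already solved, without a lactone to help.
- Comparison: Alternative 3 is better on step economy at the end. The chosen plan solves the earlier questions: the biaryl bond and C1' carbon arise together, a carboxyl carbon cannot cross-condense, and the lactone both activates the acyl group and labels O8a.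

Key step: step 4

Remark on the chemistry: the target has no stereocentre and its hindered C2'–C8 axis is drawn without configuration; it is taken as configurationally unassigned, so no atropselectivity is attempted. Primed locants refer to ring B of flavone 1; ring-D positions use flavone 2 numbering.

## Route

Step 1
Reactants: 1 2-chloro-4-methoxyphenol
Product: 2 2-chloro-6-iodo-4-methoxyphenol
Conditions: NIS, p-TsOH·H2O (cat.), MeCN, 0 °C to rt
Reagents that add atoms: N-iodosuccinimide, O=C1CCC(=O)N1I
Why: Electrophilic aromatic iodination; the hydroxyl is the strongest director, its para position is blocked by the methoxy group and C6 is its only free ortho position.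

Step 2
Reactants: 2 2-chloro-6-iodo-4-methoxyphenol; 3 4-chlorobenzenesulfonyl chloride
Product: 4 2-chloro-6-iodo-4-methoxyphenyl 4-chlorobenzenesulfonate
Conditions: Et3N, DMAP (cat.), CH2Cl2, 0 °C to rt
Reagents that add atoms: none
Why: O-Sulfonylation of an acidic 2,6-dihalophenol; the 4-chlorobenzenesulfonate is a leaving group that survives iodine–magnesium exchange at low temperature and departs on warming.

Step 3
Reactants: 5 phloroglucinol
Product: 6 1,3,5-tris(methoxymethoxy)benzene
Conditions: MOMCl, i-Pr2NEt, CH2Cl2, 0 °C to rt
Reagents that add atoms: chloromethyl methyl ether, COCCl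
Why: Threefold O-alkylation with a hard alkylating agent gives the acetal ether; the acetals direct the later ortho-lithiation and are acid-labile.

Step 4
Reactants: 4 2-chloro-6-iodo-4-methoxyphenyl 4-chlorobenzenesulfonate; 6 1,3,5-tris(methoxymethoxy)benzene; 7 carbon dioxide
Product: 13 2-chloro-4-methoxy-6-[2,4,6-tris(methoxymethoxy)phenyl]benzoic acid, via aryllithium 8 (not isolated), via aryl Grignard reagent 9 (not isolated), via magnesiated sulfonate 10 (not isolated), via aryne 11 (not isolated), via biaryl Grignard reagent 12 (not isolated)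
Conditions: 6, n-BuLi, THF, 0 °C, then MgBr2·OEt2 (gives 9); separately 4, i-PrMgCl, THF, −78 °C; 9 (1.5 equiv), −78 to 0 °C; CO2, −20 °C to rt; cold aq. citric acid
Reagents that add atoms: none
Why: Lithiation of 6 between two acetal oxygens and exchange to magnesium give 9, while iodine–magnesium exchange on 4 gives 10, which on warming expels the sulfonate to release 3-chloro-5-methoxybenzyne 11. Reagent 9 adds to the triple bond at the carbon remote from chlorine (C2'), leaving the carbanion at C1' as Grignard reagent 12, which carbon dioxide converts to the acid. The closest known reaction type is the addition of aryl Grignard reagents to arynes with electrophilic capture of the 2-magnesiated biaryl, here combined with aryne release from a 2-iodoaryl sulfonate. No ring is closed and no stereocentre is formed, ring D being symmetric. The step needs regioselective addition, which the chlorine at C6' secures by distorting the aryne and stabilising the adjacent carbanion inductively, helped by steric approach away from chlorine and outweighing the weak opposite bias of the 4'-methoxy group. It also needs exchange at iodine without attack at sulfur, secured by using magnesium and not lithium nucleophiles at −78 °C. Reagent 12 is kept at or below 0 °C so that it does not lose magnesium halide to form a second aryne, and the excess of 9 keeps 12 from adding to unreacted 11.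

Step 5
Reactants: 13 2-chloro-4-methoxy-6-[2,4,6-tris(methoxymethoxy)phenyl]benzoic acid
Product: 14 7-chloro-1,3-dihydroxy-9-methoxy-6H-benzo[c]chromen-6-one
Conditions: HCl (3 M aq.), MeOH, 55 °C
Reagents that add atoms: none
Why: Acid-catalysed acetal cleavage frees the phloroglucinol ring and the ortho carboxyl lactonises onto a flanking hydroxyl (6-membered dibenzopyranone); both flanking hydroxyls are equivalent, so one lactone results.

Step 6
Reactants: 14 7-chloro-1,3-dihydroxy-9-methoxy-6H-benzo[c]chromen-6-one
Product: 15 1,3-dihydroxy-9-methoxy-6H-benzo[c]chromen-6-one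
Conditions: H2 (1 atm), Pd/C, Et3N, THF–EtOAc, rt
Reagents that add atoms: none
Why: Base-assisted catalytic hydrodechlorination of an aryl chloride; no benzyl ether is present yet and the lactone and methyl ether are inert.

Step 7
Reactants: 15 1,3-dihydroxy-9-methoxy-6H-benzo[c]chromen-6-one
Product: 16 1,3-bis(benzyloxy)-9-methoxy-6H-benzo[c]chromen-6-one
Conditions: BnBr, K2CO3, DMF, 50 °C
Reagents that add atoms: benzyl bromide, BrCc1ccccc1
Why: Williamson etherification of both phenols under anhydrous carbonate conditions, which leave the aryl lactone closed.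

Step 8
Reactants: 16 1,3-bis(benzyloxy)-9-methoxy-6H-benzo[c]chromen-6-one; 17 2',6'-dihydroxy-4'-methoxyacetophenone
Product: 19 2-{2-[2,4-bis(benzyloxy)-6-hydroxyphenyl]-4-methoxyphenyl}-5-hydroxy-7-methoxy-4H-chromen-4-one, via diketone 18 (not isolated)
Conditions: 17, LiN(SiMe3)2 (4.2 equiv), THF, −78 to −10 °C; 16, −78 °C to rt; aq. HCl; crude 18, p-TsOH·H2O (cat.), toluene, 80 °C
Reagents that add atoms: none
Why: Crossed Claisen condensation of the acetophenone polyanion with the aryl-ester lactone expels the ring-D phenoxide and gives the 1,3-diketone, held as its enolate by the excess base. Acid-catalysed cyclodehydration through a ring-A hydroxyl then gives the aromatic pyranone, which is the thermodynamic product over any adduct of the ring-D phenol.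

Step 9
Reactants: 19 2-{2-[2,4-bis(benzyloxy)-6-hydroxyphenyl]-4-methoxyphenyl}-5-hydroxy-7-methoxy-4H-chromen-4-one
Product: 20 2-{2-[3-acetyl-4,6-bis(benzyloxy)-2-hydroxyphenyl]-4-methoxyphenyl}-5-hydroxy-7-methoxy-4H-chromen-4-one
Conditions: Ac2O, BF3·OEt2 (3 equiv), CH2Cl2, 0 °C to rt; then MeOH–H2O, 40 °C
Reagents that add atoms: acetic anhydride, CC(=O)OC(C)=O
Why: Fries-type ortho C-acetylation of the electron-rich ring-D phenol, driven by the boron chelate of the ortho-hydroxy ketone; the only free ortho position is the future C4a, and ring A is deactivated by its chelated carbonyl.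

Step 10
Reactants: 20 2-{2-[3-acetyl-4,6-bis(benzyloxy)-2-hydroxyphenyl]-4-methoxyphenyl}-5-hydroxy-7-methoxy-4H-chromen-4-one; 21 4-(benzyloxy)benzaldehyde
Product: 22 2-{2-[4,6-bis(benzyloxy)-3-{(2E)-3-[4-(benzyloxy)phenyl]prop-2-enoyl}-2-hydroxyphenyl]-4-methoxyphenyl}-5-hydroxy-7-methoxy-4H-chromen-4-one
Conditions: KOH (aq.), EtOH–THF, rt
Reagents that add atoms: none
Why: Claisen–Schmidt condensation gives the E-enone by elimination under thermodynamic control; at room temperature the pyranone of flavone 1 is protected as its 5-phenoxide.

Step 11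
Reactants: 22 the 2'-hydroxychalcone from step 10
Product: 23 5,7-bis(benzyloxy)-2-[4-(benzyloxy)phenyl]-8-[2-(5-hydroxy-7-methoxy-4-oxo-4H-chromen-2-yl)-5-methoxyphenyl]-4H-chromen-4-one
Conditions: I2 (cat.), DMSO, 120 °C
Reagents that add atoms: none
Why: Oxidative cyclisation of a 2'-hydroxychalcone (6-endo oxa-Michael addition, then iodine-mediated dehydrogenation with DMSO as terminal oxidant); the only free hydroxyl on ring D is O8a, so only the 8-linked flavone can form.

Step 12
Reactants: 23 the tri-O-benzyl biflavone from step 11
Product: 24 5,7-dihydroxy-8-[2-(5-hydroxy-7-methoxy-4-oxo-4H-chromen-2-yl)-5-methoxyphenyl]-2-(4-hydroxyphenyl)-4H-chromen-4-one (target)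
Conditions: H2 (1 atm), Pd/C, THF–MeOH, rt
Reagents that add atoms: none
Why: Hydrogenolysis of three aryl benzyl ethers; methyl ethers are untouched and the flavone double bonds are reduced far more slowly than the benzyl ethers are cleaved.

## Compound list

1 | 2-chloro-4-methoxyphenol | COc1ccc(O)c(Cl)c1 | starting material
2 | 2-chloro-6-iodo-4-methoxyphenol | COc1cc(Cl)c(O)c(I)c1 | intermediate
3 | 4-chlorobenzenesulfonyl chloride | O=S(=O)(Cl)c1ccc(Cl)cc1 | starting material
4 | 2-chloro-6-iodo-4-methoxyphenyl 4-chlorobenzenesulfonate | COc1cc(Cl)c(OS(=O)(=O)c2ccc(Cl)cc2)c(I)c1 | intermediate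
5 | phloroglucinol | Oc1cc(O)cc(O)c1 | starting material
6 | 1,3,5-tris(methoxymethoxy)benzene | COCOc1cc(OCOC)cc(OCOC)c1 | intermediate
7 | carbon dioxide | O=C=O | starting material
8 | 2,4,6-tris(methoxymethoxy)phenyllithium | COCOc1cc(OCOC)c([Li])c(OCOC)c1 | intermediate (not isolated)
9 | 2,4,6-tris(methoxymethoxy)phenylmagnesium bromide | COCOc1cc(OCOC)c([Mg]Br)c(OCOC)c1 | intermediate (not isolated)
10 | [3-chloro-2-(4-chlorobenzenesulfonyloxy)-5-methoxyphenyl]magnesium chloride | COc1cc(Cl)c(OS(=O)(=O)c2ccc(Cl)cc2)c([Mg]Cl)c1 | intermediate (not isolated)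
11 | 3-chloro-5-methoxybenzyne | COC1=CC#CC(Cl)=C1 | intermediate (not isolated)
12 | {2-chloro-4-methoxy-6-[2,4,6-tris(methoxymethoxy)phenyl]phenyl}magnesium bromide | COc1cc(Cl)c([Mg]Br)c(-c2c(OCOC)cc(OCOC)cc2OCOC)c1 | intermediate (not isolated)
13 | 2-chloro-4-methoxy-6-[2,4,6-tris(methoxymethoxy)phenyl]benzoic acid | COc1cc(Cl)c(C(=O)O)c(-c2c(OCOC)cc(OCOC)cc2OCOC)c1 | intermediate
14 | 7-chloro-1,3-dihydroxy-9-methoxy-6H-benzo[c]chromen-6-one | COc1cc(Cl)c2C(=O)Oc3cc(O)cc(O)c3-c2c1 | intermediate
15 | 1,3-dihydroxy-9-methoxy-6H-benzo[c]chromen-6-one | COc1ccc2C(=O)Oc3cc(O)cc(O)c3-c2c1 | intermediate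
16 | 1,3-bis(benzyloxy)-9-methoxy-6H-benzo[c]chromen-6-one | COc1ccc2C(=O)Oc3cc(OCc4ccccc4)cc(OCc4ccccc4)c3-c2c1 | intermediate
17 | 2',6'-dihydroxy-4'-methoxyacetophenone | CC(=O)c1c(O)cc(OC)cc1O | starting material
18 | 1-{2-[2,4-bis(benzyloxy)-6-hydroxyphenyl]-4-methoxyphenyl}-3-(2,6-dihydroxy-4-methoxyphenyl)propane-1,3-dione | COc1cc(O)c(C(=O)CC(=O)c2ccc(OC)cc2-c2c(O)cc(OCc3ccccc3)cc2OCc2ccccc2)c(O)c1 | intermediate (not isolated)
19 | 2-{2-[2,4-bis(benzyloxy)-6-hydroxyphenyl]-4-methoxyphenyl}-5-hydroxy-7-methoxy-4H-chromen-4-one | COc1cc(O)c2c(=O)cc(-c3ccc(OC)cc3-c3c(O)cc(OCc4ccccc4)cc3OCc3ccccc3)oc2c1 | intermediate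
20 | 2-{2-[3-acetyl-4,6-bis(benzyloxy)-2-hydroxyphenyl]-4-methoxyphenyl}-5-hydroxy-7-methoxy-4H-chromen-4-one | COc1cc(O)c2c(=O)cc(-c3ccc(OC)cc3-c3c(O)c(C(C)=O)c(OCc4ccccc4)cc3OCc3ccccc3)oc2c1 | intermediate
21 | 4-(benzyloxy)benzaldehyde | O=Cc1ccc(OCc2ccccc2)cc1 | starting material
22 | 2-{2-[4,6-bis(benzyloxy)-3-{(2E)-3-[4-(benzyloxy)phenyl]prop-2-enoyl}-2-hydroxyphenyl]-4-methoxyphenyl}-5-hydroxy-7-methoxy-4H-chromen-4-one | COc1cc(O)c2c(=O)cc(-c3ccc(OC)cc3-c3c(O)c(C(=O)/C=C/c4ccc(OCc5ccccc5)cc4)c(OCc4ccccc4)cc3OCc3ccccc3)oc2c1 | intermediate
23 | 5,7-bis(benzyloxy)-2-[4-(benzyloxy)phenyl]-8-[2-(5-hydroxy-7-methoxy-4-oxo-4H-chromen-2-yl)-5-methoxyphenyl]-4H-chromen-4-one | COc1ccc(-c2cc(=O)c3c(O)cc(OC)cc3o2)c(-c2c(OCc3ccccc3)cc(OCc3ccccc3)c3c(=O)cc(-c4ccc(OCc5ccccc5)cc4)oc23)c1 | intermediate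
24 | 5,7-dihydroxy-8-[2-(5-hydroxy-7-methoxy-4-oxo-4H-chromen-2-yl)-5-methoxyphenyl]-2-(4-hydroxyphenyl)-4H-chromen-4-one | COc1ccc(-c2cc(=O)c3c(O)cc(OC)cc3o2)c(-c2c(O)cc(O)c3c(=O)cc(-c4ccc(O)cc4)oc23)c1 | target

## Step count and least certain steps

Total: 12 steps. Longest linear sequence: 11 steps (steps 1, 2 and 4 to 12, from compound 1).

**Step 4 (key step).** The most likely failures are leakage of regiocontrol in the addition to the aryne and collapse of the ortho-chloro Grignard reagent 12 into a second aryne before carboxylation; the hindered reagent 9 may also add slowly, so that 11 is consumed by oligomerisation. The fallback leaves the aryne logic for a cross-coupling. It sets out from 6 and returns at 15. Compound 6 is lithiated and borylated with 2-isopropoxy-4,4,5,5-tetramethyl-1,3,2-dioxaborolane to 2-[2,4,6-tris(methoxymethoxy)phenyl]-4,4,5,5-tetramethyl-1,3,2-dioxaborolane F1. Suzuki–Miyaura coupling of F1 with methyl 2-bromo-4-methoxybenzoate F2 (Pd(OAc)2, SPhos, K3PO4, toluene–water) should give methyl 4-methoxy-2-[2,4,6-tris(methoxymethoxy)phenyl]benzoate F3. HCl in methanol then removes the acetals and closes the lactone to 15. This is shorter to 15, but it is no longer the three-component construction and it depends on a 2,6-dioxygenated arylboron reagent that is prone to protodeboronation.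

**Step 8.** The liberated ring-D phenol may re-add to the diketone carbonyl, reversing the Claisen condensation or diverting the cyclodehydration to a benzochromene ketal; the polyanion of 17 may also react sluggishly because of poor solubility. The fallback caps the phenol before the diketone exists. It sets out from 16 and returns at 19. Lactone 16 is opened with the chloromagnesium amide of N,O-dimethylhydroxylamine (MeNH(OMe)·HCl, i-PrMgCl) to 2-[2,4-bis(benzyloxy)-6-hydroxyphenyl]-N,4-dimethoxy-N-methylbenzamide F4. Silylation (TBSCl, imidazole) gives the tert-butyldimethylsilyl ether of that amide F5. Acylation of the polyanion of 17 by F5 gives the silyl-protected diketone F6, and p-TsOH·H2O in toluene closes ring C to the silyl ether of 19 F7. Bu4NF then returns 19.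

**Step 9.** The benzyl ether ortho to the new acetyl group may be lost under the Lewis acid, which would free O5 and reopen the 6-linked pathway; acylation may also drift to the ring-D carbon between the two benzyl ethers. The fallback avoids Lewis-acid acylation and the hydroxide step. It sets out from 19 and returns at 23, replacing steps 9 to 11. Ortho-formylation of 19 (MgCl2, Et3N, paraformaldehyde, MeCN, reflux) gives 2-{2-[4,6-bis(benzyloxy)-3-formyl-2-hydroxyphenyl]-4-methoxyphenyl}-5-hydroxy-7-methoxy-4H-chromen-4-one F8. Excess lithium acetylide of 1-(benzyloxy)-4-ethynylbenzene F9 at −78 °C adds to the aldehyde to give the racemic propargylic alcohol F10; the chromone carbonyl, deactivated as its 5-phenoxide, is far less electrophilic. MnO2 oxidises F10 to the ynone F11, and base (K2CO3, acetone) closes ring E by 6-endo-dig addition of the phenol to give 23.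

**Step 10.** Hydroxide may open the pyranone of flavone 1 during the slow condensation of the hindered ketone. The fallback forms the C2–C3 bond by acylation instead of an aldol. It sets out from 20 and returns at 23, replacing steps 10 and 11. The polyanion of 20 (LiN(SiMe3)2, THF, −78 °C) is C-acylated with 4-(benzyloxy)benzoyl chloride F12 to the 1,3-diketone F13. Catalytic p-TsOH·H2O in toluene then cyclodehydrates F13 to 23.

**Step 12.** Over-reduction of a C2–C3 double bond to the flavanone, or incomplete cleavage of the hindered benzyl ethers, is the risk. The fallback is a Lewis-acid debenzylation, from 23 to 24: BCl3 with pentamethylbenzene as cation scavenger in CH2Cl2 at −78 °C, which spares aryl methyl ethers not adjacent to a carbonyl. No new compound arises (F0).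

## Further compounds

F1 | step 4 | 2-[2,4,6-tris(methoxymethoxy)phenyl]-4,4,5,5-tetramethyl-1,3,2-dioxaborolane | COCOc1cc(OCOC)c(B2OC(C)(C)C(C)(C)O2)c(OCOC)c1
F2 | step 4 | methyl 2-bromo-4-methoxybenzoate | COC(=O)c1ccc(OC)cc1Br
F3 | step 4 | methyl 4-methoxy-2-[2,4,6-tris(methoxymethoxy)phenyl]benzoate | COC(=O)c1ccc(OC)cc1-c1c(OCOC)cc(OCOC)cc1OCOC
F4 | step 8 | 2-[2,4-bis(benzyloxy)-6-hydroxyphenyl]-N,4-dimethoxy-N-methylbenzamide | CON(C)C(=O)c1ccc(OC)cc1-c1c(O)cc(OCc2ccccc2)cc1OCc1ccccc1
F5 | step 8 | 2-[2,4-bis(benzyloxy)-6-(tert-butyldimethylsilyloxy)phenyl]-N,4-dimethoxy-N-methylbenzamide | CON(C)C(=O)c1ccc(OC)cc1-c1c(O[Si](C)(C)C(C)(C)C)cc(OCc2ccccc2)cc1OCc1ccccc1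
F6 | step 8 | 1-{2-[2,4-bis(benzyloxy)-6-(tert-butyldimethylsilyloxy)phenyl]-4-methoxyphenyl}-3-(2,6-dihydroxy-4-methoxyphenyl)propane-1,3-dione | COc1cc(O)c(C(=O)CC(=O)c2ccc(OC)cc2-c2c(O[Si](C)(C)C(C)(C)C)cc(OCc3ccccc3)cc2OCc2ccccc2)c(O)c1
F7 | step 8 | 2-{2-[2,4-bis(benzyloxy)-6-(tert-butyldimethylsilyloxy)phenyl]-4-methoxyphenyl}-5-hydroxy-7-methoxy-4H-chromen-4-one | COc1cc(O)c2c(=O)cc(-c3ccc(OC)cc3-c3c(O[Si](C)(C)C(C)(C)C)cc(OCc4ccccc4)cc3OCc3ccccc3)oc2c1
F8 | step 9 | 2-{2-[4,6-bis(benzyloxy)-3-formyl-2-hydroxyphenyl]-4-methoxyphenyl}-5-hydroxy-7-methoxy-4H-chromen-4-one | COc1cc(O)c2c(=O)cc(-c3ccc(OC)cc3-c3c(O)c(C=O)c(OCc4ccccc4)cc3OCc3ccccc3)oc2c1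
F9 | step 9 | 1-(benzyloxy)-4-ethynylbenzene | C#Cc1ccc(OCc2ccccc2)cc1
F10 | step 9 | 2-{2-[4,6-bis(benzyloxy)-3-{3-[4-(benzyloxy)phenyl]-1-hydroxyprop-2-yn-1-yl}-2-hydroxyphenyl]-4-methoxyphenyl}-5-hydroxy-7-methoxy-4H-chromen-4-one (racemic) | COc1cc(O)c2c(=O)cc(-c3ccc(OC)cc3-c3c(O)c(C(O)C#Cc4ccc(OCc5ccccc5)cc4)c(OCc4ccccc4)cc3OCc3ccccc3)oc2c1
F11 | step 9 | 2-{2-[4,6-bis(benzyloxy)-3-{3-[4-(benzyloxy)phenyl]prop-2-ynoyl}-2-hydroxyphenyl]-4-methoxyphenyl}-5-hydroxy-7-methoxy-4H-chromen-4-one | COc1cc(O)c2c(=O)cc(-c3ccc(OC)cc3-c3c(O)c(C(=O)C#Cc4ccc(OCc5ccccc5)cc4)c(OCc4ccccc4)cc3OCc3ccccc3)oc2c1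
F12 | step 10 | 4-(benzyloxy)benzoyl chloride | O=C(Cl)c1ccc(OCc2ccccc2)cc1
F13 | step 10 | 1-[4-(benzyloxy)phenyl]-3-{4,6-bis(benzyloxy)-2-hydroxy-3-[2-(5-hydroxy-7-methoxy-4-oxo-4H-chromen-2-yl)-5-methoxyphenyl]phenyl}propane-1,3-dione | COc1cc(O)c2c(=O)cc(-c3ccc(OC)cc3-c3c(O)c(C(=O)CC(=O)c4ccc(OCc5ccccc5)cc4)c(OCc4ccccc4)cc3OCc3ccccc3)oc2c1
F0 | step 12 | none | none
A1 | alternative 1 | 5-(benzyloxy)-2-[4-(benzyloxy)phenyl]-7-hydroxy-8-(3-methoxyphenyl)-4H-chromen-4-one | COc1cccc(c1)-c1c(O)cc(OCc2ccccc2)c2c(=O)cc(-c3ccc(OCc4ccccc4)cc3)oc12
A2 | alternative 1 | lactone bridging O7 of flavone 2 and the C1' carbonyl of ring B (5-benzyloxy, 4'-benzyloxy, ring-B methoxy) | COc1ccc2c(c1)-c1c(OC2=O)cc(OCc2ccccc2)c2c(=O)cc(-c3ccc(OCc4ccccc4)cc3)oc12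
A3 | alternative 2 | 3-ethoxycyclobut-2-en-1-one | CCOC1=CC(=O)C1
A4 | alternative 2 | {[(2-bromo-5-methoxyphenyl)ethynyl]oxy}tri(propan-2-yl)silane | COc1ccc(Br)c(C#CO[Si](C(C)C)(C(C)C)C(C)C)c1
A5 | alternative 2 | 2-(2-bromo-5-methoxyphenyl)-5-ethoxy-3-(triisopropylsilyloxy)phenol | CCOc1cc(O)c(-c2cc(OC)ccc2Br)c(O[Si](C(C)C)(C(C)C)C(C)C)c1
A6 | alternative 3 | (2E)-3-{2-[4,6-bis(benzyloxy)-3-{(2E)-3-[4-(benzyloxy)phenyl]prop-2-enoyl}-2-hydroxyphenyl]-4-methoxyphenyl}-1-(2,6-dihydroxy-4-methoxyphenyl)prop-2-en-1-one | COc1cc(O)c(C(=O)/C=C/c2ccc(OC)cc2-c2c(O)c(C(=O)/C=C/c3ccc(OCc4ccccc4)cc3)c(OCc3ccccc3)cc2OCc2ccccc2)c(O)c1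
A7 | alternative 3 | tri-O-benzyl ether of the target with free 5-hydroxyl on flavone 1 (same structure as 23) | COc1ccc(-c2cc(=O)c3c(O)cc(OC)cc3o2)c(-c2c(OCc3ccccc3)cc(OCc3ccccc3)c3c(=O)cc(-c4ccc(OCc5ccccc5)cc4)oc23)c1
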